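**Strategy.** Daucane numbering: C1 quaternary ring-fusion carbon, C4 carbinol, C5 ring-fusion CH, C6 ester carbon, C7 CH2, C8=C9 alkene, C10 ketone. The cycloheptenone is cut into C7–C8=C9–C10 and C6–C5–C1. A chromium methoxy(cyclopentenyl)carbene (carbene carbon C6, alkene C5=C1) and the silyl dienol ether of 3-methylbut-2-enal undergo a formal [4+3] cycloaddition, cyclopropanation then Cope rearrangement of the cis-divinylcyclopropane, forming C6–C7 and the quaternary C1–C10 bond in one operation. The step exploits the C8=C9 double bond flanked by C7 and C10 in the seven-membered ring and the oxygens on C6 and C10. A temporary C4 silyloxy stereocentre on the carbene partner steers the facial course.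

Key step: step 5

Remark: β denotes the face of the C1 methyl group (target: 1β-Me, 4β-OH, 5α-H, 6β-acyloxy); compounds 1 and 13 are taken as catalogue items.

**Step 1**
Reactants: 1 2-bromo-3-methylcyclopent-2-en-1-one
Product: 2 (S)-2-bromo-3-methylcyclopent-2-en-1-ol
Conditions: (R)-2-methyl-CBS-oxazaborolidine [(R)-1-methyl-3,3-diphenyltetrahydro-1H,3H-pyrrolo[1,2-c][1,3,2]oxazaborole] (10 mol %), BH3·SMe2, THF, −20 °C
Reagents that add atoms: none
Why: Corey–Bakshi–Shibata reduction, in which the bromoalkenyl arm acts as the larger ketone substituent so that the (R)-oxazaborolidine–borane complex should give the (S)-carbinol, the stereocentre from which all others are later derived.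

**Step 2**
Reactants: 2 (S)-2-bromo-3-methylcyclopent-2-en-1-ol
Product: 3 (S)-[(2-bromo-3-methylcyclopent-2-en-1-yl)oxy](tert-butyl)dimethylsilane
Conditions: TBSCl, imidazole, DMF, rt
Reagents that add atoms: tert-butyldimethylsilyl chloride, CC(C)(C)[Si](C)(C)Cl
Why: Standard imidazole-promoted silylation installs a base-stable group whose bulk will later shield the β-face of the cyclopentene, the stereocentre being untouched.

**Step 3**
Reactants: 3 (S)-[(2-bromo-3-methylcyclopent-2-en-1-yl)oxy](tert-butyl)dimethylsilane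
Product: 6 pentacarbonyl{methoxy[(S)-5-(tert-butyldimethylsilyloxy)-2-methylcyclopent-1-en-1-yl]methylidene}chromium, via alkenyllithium 4 (not isolated), via lithium acylchromate 5 (not isolated)
Conditions: t-BuLi (2 equiv), Et2O, −78 °C; Cr(CO)6, −78 °C → rt; Me3OBF4, CH2Cl2, 0 °C
Reagents that add atoms: chromium hexacarbonyl, O=C=[Cr](=C=O)(=C=O)(=C=O)(=C=O)=C=O; trimethyloxonium tetrafluoroborate, C[O+](C)C.F[B-](F)(F)F
Why: Fischer carbene synthesis, in which bromine–lithium exchange gives alkenyllithium 4, addition to a carbonyl ligand gives acylchromate 5 (this carbon becomes C6) and hard O-methylation gives the alkoxycarbene complex of zerovalent chromium without touching the silyl ether or the stereocentre.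

**Step 4**
Reactants: 7 3-methylbut-2-enal
Product: 8 (E)-tert-butyldimethyl[(3-methylbuta-1,3-dien-1-yl)oxy]silane
Conditions: TBSOTf, Et3N, Et2O, 0 °C → rt
Reagents that add atoms: tert-butyldimethylsilyl trifluoromethanesulfonate, CC(C)(C)[Si](C)(C)OS(=O)(=O)C(F)(F)F
Why: Silyl dienol ether formation by carbonyl silylation and γ-deprotonation should give the conjugated 1-silyloxydiene with (E)-enol ether geometry.

**Step 5**
Reactants: 6 pentacarbonyl{methoxy[(S)-5-(tert-butyldimethylsilyloxy)-2-methylcyclopent-1-en-1-yl]methylidene}chromium; 8 (E)-tert-butyldimethyl[(3-methylbuta-1,3-dien-1-yl)oxy]silane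
Product: 10 6-methoxy-1β,8-dimethyl-4β,10α-bis(tert-butyldimethylsilyloxy)bicyclo[5.3.0]deca-5,8-diene (daucane numbering), via cis-divinylcyclopropane 9 (not isolated)
Conditions: 8 (4 equiv), toluene, 90 °C then 120 °C, sealed tube, Ar
Reagents that add atoms: none
Why: The electrophilic carbene carbon C6 of 6 is attacked by the terminal CH2 (C7) of the vinylogous silyl enol ether 8 and the carbene is transferred to the C7=C8 bond with loss of the pentacarbonylchromium fragment, giving the 1-alkoxy-1,2-divinylcyclopropane 9, which then undergoes a [3,3]-sigmatropic (Cope) shift through a boat transition state that cleaves C6–C8 and joins C10 to C1, any trans isomer of 9 feeding in by reversible homolysis of its doubly allylic, alkoxy-substituted ring bond. The closest known reaction type is the formal [4+3] cycloaddition of alkenyl Fischer carbene complexes (and of rhodium vinylcarbenoids) with electron-rich 1,3-dienes by tandem cyclopropanation and divinylcyclopropane rearrangement. The three-membered ring is closed by [2+1] carbene transfer and the seven-membered ring by ring expansion of that cyclopropane in the 3,3-shift, so C6–C7 and C1–C10 are both in place after one operation. The quaternary centre C1 is controlled by the C4 silyloxy group, which should keep to the outer face of the cyclopentene in the boat transition state so that C10 bonds anti to it and the C1 methyl ends syn to it, while the (E)-geometry of 8 places the C10 silyloxy group trans to that methyl at a centre that is later oxidised away. The step needs site selectivity for the terminal 1,1-disubstituted diene bond over the enol ether bond, which attack at the unhindered nucleophilic terminus should secure, and cyclopropanation in preference to Diels–Alder addition across the alkenyl group, which the fully substituted, twisted C5=C1 bond should secure.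

**Step 6**
Reactants: 10 6-methoxy-1β,8-dimethyl-4β,10α-bis(tert-butyldimethylsilyloxy)bicyclo[5.3.0]deca-5,8-diene
Product: 11 1β,8-dimethyl-4β,10α-bis(tert-butyldimethylsilyloxy)-5αH-bicyclo[5.3.0]dec-8-en-6-one (trans-fused)
Conditions: 0.5 M aq. HCl, THF, 0 °C
Reagents that add atoms: water, O
Why: Enol ether hydrolysis, in which C5 should be protonated from the α-face, opposite the C1 methyl and C4 silyloxy groups, setting the trans ring fusion under kinetic control before water converts the oxocarbenium ion into the C6 ketone, under conditions too mild for enolisation or β-elimination of the silyloxy group.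

**Step 7**
Reactants: 11 1β,8-dimethyl-4β,10α-bis(tert-butyldimethylsilyloxy)-5αH-bicyclo[5.3.0]dec-8-en-6-one
Product: 12 1β,8-dimethyl-4β,10α-bis(tert-butyldimethylsilyloxy)-5αH-bicyclo[5.3.0]dec-8-en-6β-ol
Conditions: NaBH4, MeOH/THF, −40 °C
Reagents that add atoms: none
Why: Borohydride reduction, in which hydride should approach C6 from the α-face, away from the axial C1 methyl and the C4 silyloxy group, to give the 6β-alcohol (6α-H cis to 5α-H) while the isolated alkene and silyl ethers are inert.

**Step 8**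
Reactants: 12 1β,8-dimethyl-4β,10α-bis(tert-butyldimethylsilyloxy)-5αH-bicyclo[5.3.0]dec-8-en-6β-ol; 13 4-(allyloxy)-3-methoxybenzoic acid
Product: 15 6β-[4-(allyloxy)-3-methoxybenzoyloxy]-1β,8-dimethyl-4β,10α-bis(tert-butyldimethylsilyloxy)-5αH-bicyclo[5.3.0]dec-8-ene, via mixed anhydride 14 (not isolated)
Conditions: 13, 2,4,6-trichlorobenzoyl chloride, Et3N, toluene, rt; then 12, 4-(dimethylamino)pyridine, 50 °C
Reagents that add atoms: none
Why: Yamaguchi esterification, in which mixed anhydride 14 acylates the hindered secondary alcohol through its acylpyridinium salt with retention at C6, the phenol being masked as an allyl ether that should survive every later step.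

**Step 9**
Reactants: 15 6β-[4-(allyloxy)-3-methoxybenzoyloxy]-1β,8-dimethyl-4β,10α-bis(tert-butyldimethylsilyloxy)-5αH-bicyclo[5.3.0]dec-8-ene
Product: 16 6β-[4-(allyloxy)-3-methoxybenzoyloxy]-1β,8-dimethyl-5αH-bicyclo[5.3.0]dec-8-ene-4β,10α-diol
Conditions: HF·pyridine, pyridine, THF, 0 °C → rt
Reagents that add atoms: none
Why: Acidic fluoride desilylation cleaves both secondary silyl ethers and avoids the alkoxide that would trigger 1,3-acyl migration from O6 to O4.

**Step 10**
Reactants: 16 6β-[4-(allyloxy)-3-methoxybenzoyloxy]-1β,8-dimethyl-5αH-bicyclo[5.3.0]dec-8-ene-4β,10α-diol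
Product: 17 6β-[4-(allyloxy)-3-methoxybenzoyloxy]-1β,8-dimethyl-5αH-bicyclo[5.3.0]dec-8-ene-4,10-dione
Conditions: Dess–Martin periodinane, pyridine, CH2Cl2, 0 °C → rt
Reagents that add atoms: none
Why: Dess–Martin oxidation converts the allylic C10 alcohol into the enone and the C4 alcohol into the cyclopentanone in one pot under near-neutral conditions that should spare the β-acyloxy ketone from elimination and C5 from epimerisation.

**Step 11**
Reactants: 17 6β-[4-(allyloxy)-3-methoxybenzoyloxy]-1β,8-dimethyl-5αH-bicyclo[5.3.0]dec-8-ene-4,10-dione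
Product: 18 6β-[4-(allyloxy)-3-methoxybenzoyloxy]-4β-hydroxy-5αH-dauc-8-en-10-one
Conditions: iPrMgCl, CeCl3, THF, −78 °C; aq. NH4Cl
Reagents that add atoms: isopropylmagnesium chloride, CC(C)[Mg]Cl
Why: Organocerium 1,2-addition, in which the weakly basic, oxophilic isopropylcerium reagent should prefer the saturated cyclopentanone over the neopentyl conjugated C10 carbonyl and the aryl ester and should attack from the α-face, opposite the axial C1 methyl and the C6 substituent, to set the 4β-hydroxy-4α-isopropyl centre.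

**Step 12**
Reactants: 18 6β-[4-(allyloxy)-3-methoxybenzoyloxy]-4β-hydroxy-5αH-dauc-8-en-10-one
Product: 19 6β-(4-hydroxy-3-methoxybenzoyloxy)-4β-hydroxy-5αH-dauc-8-en-10-one (CNP0136950.1)
Conditions: Pd(PPh3)4 (5 mol %), morpholine, THF, rt
Reagents that add atoms: none
Why: Tsuji–Trost-type deallylation, in which zerovalent palladium ionises the aryl allyl ether and morpholine traps the allyl unit, should free the phenol without touching the enone, tertiary alcohol or ester.

**Compound list**

1 | 2-bromo-3-methylcyclopent-2-en-1-one | CC1=C(Br)C(=O)CC1 | starting material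
2 | (S)-2-bromo-3-methylcyclopent-2-en-1-ol | O[C@H]1CCC(C)=C1Br | intermediate
3 | (S)-[(2-bromo-3-methylcyclopent-2-en-1-yl)oxy](tert-butyl)dimethylsilane | CC(C)(C)[Si](C)(C)O[C@H]1CCC(C)=C1Br | intermediate
4 | [(S)-5-(tert-butyldimethylsilyloxy)-2-methylcyclopent-1-en-1-yl]lithium | CC(C)(C)[Si](C)(C)O[C@H]1CCC(C)=C1[Li] | intermediate
5 | lithium pentacarbonyl{[(S)-5-(tert-butyldimethylsilyloxy)-2-methylcyclopent-1-en-1-yl]carbonyl}chromate | [Li+].CC(C)(C)[Si](C)(C)O[C@H]1CCC(C)=C1C([O-])=[Cr](=C=O)(=C=O)(=C=O)(=C=O)=C=O | intermediate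
6 | pentacarbonyl{methoxy[(S)-5-(tert-butyldimethylsilyloxy)-2-methylcyclopent-1-en-1-yl]methylidene}chromium | CC(C)(C)[Si](C)(C)O[C@H]1CCC(C)=C1C(OC)=[Cr](=C=O)(=C=O)(=C=O)(=C=O)=C=O | intermediate
7 | 3-methylbut-2-enal | CC(C)=CC=O | starting material
8 | (E)-tert-butyldimethyl[(3-methylbuta-1,3-dien-1-yl)oxy]silane | C=C(C)/C=C/O[Si](C)(C)C(C)(C)C | intermediate
9 | cis-1-methoxy-2-methyl-1-[(S)-5-(tert-butyldimethylsilyloxy)-2-methylcyclopent-1-en-1-yl]-2-[(E)-2-(tert-butyldimethylsilyloxy)ethenyl]cyclopropane (productive diastereomer shown) | CO[C@]1(C[C@]1(C)/C=C/O[Si](C)(C)C(C)(C)C)C2=C(C)CC[C@@H]2O[Si](C)(C)C(C)(C)C | intermediate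
10 | 6-methoxy-1β,8-dimethyl-4β,10α-bis(tert-butyldimethylsilyloxy)bicyclo[5.3.0]deca-5,8-diene | COC1=C2[C@@H](O[Si](C)(C)C(C)(C)C)CC[C@]2(C)[C@H](O[Si](C)(C)C(C)(C)C)C=C(C)C1 | intermediate
11 | 1β,8-dimethyl-4β,10α-bis(tert-butyldimethylsilyloxy)-5αH-bicyclo[5.3.0]dec-8-en-6-one | O=C1CC(C)=C[C@@H](O[Si](C)(C)C(C)(C)C)[C@@]2(C)CC[C@H](O[Si](C)(C)C(C)(C)C)[C@H]12 | intermediate
12 | 1β,8-dimethyl-4β,10α-bis(tert-butyldimethylsilyloxy)-5αH-bicyclo[5.3.0]dec-8-en-6β-ol | O[C@@H]1CC(C)=C[C@@H](O[Si](C)(C)C(C)(C)C)[C@@]2(C)CC[C@H](O[Si](C)(C)C(C)(C)C)[C@H]12 | intermediate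
13 | 4-(allyloxy)-3-methoxybenzoic acid | COc1cc(C(=O)O)ccc1OCC=C | starting material
14 | 4-(allyloxy)-3-methoxybenzoic 2,4,6-trichlorobenzoic anhydride | COc1cc(C(=O)OC(=O)c2c(Cl)cc(Cl)cc2Cl)ccc1OCC=C | intermediate
15 | 6β-[4-(allyloxy)-3-methoxybenzoyloxy]-1β,8-dimethyl-4β,10α-bis(tert-butyldimethylsilyloxy)-5αH-bicyclo[5.3.0]dec-8-ene | COc1cc(C(=O)O[C@@H]2CC(C)=C[C@@H](O[Si](C)(C)C(C)(C)C)[C@@]3(C)CC[C@H](O[Si](C)(C)C(C)(C)C)[C@H]23)ccc1OCC=C | intermediate
16 | 6β-[4-(allyloxy)-3-methoxybenzoyloxy]-1β,8-dimethyl-5αH-bicyclo[5.3.0]dec-8-ene-4β,10α-diol | COc1cc(C(=O)O[C@@H]2CC(C)=C[C@@H](O)[C@@]3(C)CC[C@H](O)[C@H]23)ccc1OCC=C | intermediate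
17 | 6β-[4-(allyloxy)-3-methoxybenzoyloxy]-1β,8-dimethyl-5αH-bicyclo[5.3.0]dec-8-ene-4,10-dione | COc1cc(C(=O)O[C@@H]2CC(C)=CC(=O)[C@@]3(C)CCC(=O)[C@H]23)ccc1OCC=C | intermediate
18 | 6β-[4-(allyloxy)-3-methoxybenzoyloxy]-4β-hydroxy-5αH-dauc-8-en-10-one | COc1cc(C(=O)O[C@@H]2CC(C)=CC(=O)[C@@]3(C)CC[C@@](O)(C(C)C)[C@H]23)ccc1OCC=C | intermediate
19 | 6β-(4-hydroxy-3-methoxybenzoyloxy)-4β-hydroxy-5αH-dauc-8-en-10-one | COc1cc(C(=O)O[C@@H]2CC(C)=CC(=O)[C@@]3(C)CC[C@@](O)(C(C)C)[C@H]23)ccc1O | target

**Step count.** Total: 12 steps. Longest linear sequence: 11 steps (steps 1, 2, 3 and 5 to 12; step 4 is the side branch).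

**Steps most likely to fail**

Step 5. The crowded carbene complex may decompose thermally, or undergo metathesis at the enol ether bond, before carbene transfer to the diene. The rearrangement may also stall at the divinylcyclopropane, because bond formation at the fully substituted C1 is slow, or proceed with poor facial selectivity. The fallback keeps the same two bond formations but makes them by an anionic, chromium-free Brook-rearrangement-mediated [3+4] annulation; it sets out from 3 and comes back at 11. Bromine–lithium exchange as in step 3 and quenching of 4 with 4-morpholinecarbonyl chloride should give the morpholine amide F1, which with PhMe2SiLi (THF, −78 °C) should give the acylsilane F2. Separately, Claisen condensation of acetone with ethyl formate (NaOMe) gives sodium (E)-3-oxobut-1-en-1-olate F3, which TBSCl converts into (E)-4-(tert-butyldimethylsilyloxy)but-3-en-2-one F4. The lithium enolate of F4 (LDA, THF, −80 °C) is added to F2 and warmed to −30 °C. 1,2-Addition, Brook rearrangement, closure to the cis-divinylcyclopropanediolate and anionic oxy-Cope shift should then form C6–C7 and C1–C10, again anti to the C4 silyloxy group. Trapping the resulting C8 enolate with PhNTf2 should give the enol triflate F5. Coupling with Me2CuLi installs the C8 methyl group to give the silyl enol ether F6, and dilute HCl in THF at 0 °C hydrolyses it to ketone 11.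

Step 11. The basic reagent may enolise the C4 ketone, with β-elimination of the C6 acyloxy group, or add to the ester or the C10 carbonyl instead of the cyclopentanone. The fallback introduces the isopropyl group before any ester is present; it sets out from 12 and comes back at 18. Alcohol 12 is protected with 4-methoxybenzyl 2,2,2-trichloroacetimidate and catalytic La(OTf)3 as the 4-methoxybenzyl ether F7. HF·pyridine gives the diol F8 and Dess–Martin periodinane the dione F9. Addition of iPrMgCl/CeCl3 then meets only a β-alkoxy ketone and should give the tertiary carbinol F10. DDQ in wet CH2Cl2 removes the benzyl ether to give 4β,6β-dihydroxy-5αH-dauc-8-en-10-one F11. Yamaguchi esterification with 13 acylates only the secondary C6 hydroxyl and gives 18.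

Step 7. Hydride delivery on the flexible seven-membered ring may show poor facial selectivity and give mainly the 6α-alcohol. The fallback replaces acylation with retention by esterification with inversion; it sets out from 11 and comes back at 15. The 6α-alcohol F12 obtained from 11 is treated with acid 13, PPh3 and diisopropyl azodicarboxylate in toluene (Mitsunobu reaction). SN2 displacement at C6 by the carboxylate should give the 6β-ester 15 directly.

**Further compounds**

F1 | step 5 | [(S)-5-(tert-butyldimethylsilyloxy)-2-methylcyclopent-1-en-1-yl](morpholin-4-yl)methanone | CC(C)(C)[Si](C)(C)O[C@H]1CCC(C)=C1C(=O)N1CCOCC1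
F2 | step 5 | [(S)-5-(tert-butyldimethylsilyloxy)-2-methylcyclopent-1-en-1-yl][dimethyl(phenyl)silyl]methanone | CC(C)(C)[Si](C)(C)O[C@H]1CCC(C)=C1C(=O)[Si](C)(C)c1ccccc1
F3 | step 5 | sodium (E)-3-oxobut-1-en-1-olate | [Na+].CC(=O)/C=C/[O-]
F4 | step 5 | (E)-4-(tert-butyldimethylsilyloxy)but-3-en-2-one | CC(=O)/C=C/O[Si](C)(C)C(C)(C)C
F5 | step 5 | 6-[dimethyl(phenyl)silyloxy]-1β-methyl-4β,10α-bis(tert-butyldimethylsilyloxy)bicyclo[5.3.0]deca-5,8-dien-8-yl trifluoromethanesulfonate | C[Si](C)(c1ccccc1)OC1=C2[C@@H](O[Si](C)(C)C(C)(C)C)CC[C@]2(C)[C@H](O[Si](C)(C)C(C)(C)C)C=C(OS(=O)(=O)C(F)(F)F)C1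
F6 | step 5 | 6-[dimethyl(phenyl)silyloxy]-1β,8-dimethyl-4β,10α-bis(tert-butyldimethylsilyloxy)bicyclo[5.3.0]deca-5,8-diene | C[Si](C)(c1ccccc1)OC1=C2[C@@H](O[Si](C)(C)C(C)(C)C)CC[C@]2(C)[C@H](O[Si](C)(C)C(C)(C)C)C=C(C)C1
F7 | step 11 | 6β-(4-methoxybenzyloxy)-1β,8-dimethyl-4β,10α-bis(tert-butyldimethylsilyloxy)-5αH-bicyclo[5.3.0]dec-8-ene | COc1ccc(CO[C@@H]2CC(C)=C[C@@H](O[Si](C)(C)C(C)(C)C)[C@@]3(C)CC[C@H](O[Si](C)(C)C(C)(C)C)[C@H]23)cc1
F8 | step 11 | 6β-(4-methoxybenzyloxy)-1β,8-dimethyl-5αH-bicyclo[5.3.0]dec-8-ene-4β,10α-diol | COc1ccc(CO[C@@H]2CC(C)=C[C@@H](O)[C@@]3(C)CC[C@H](O)[C@H]23)cc1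
F9 | step 11 | 6β-(4-methoxybenzyloxy)-1β,8-dimethyl-5αH-bicyclo[5.3.0]dec-8-ene-4,10-dione | COc1ccc(CO[C@@H]2CC(C)=CC(=O)[C@@]3(C)CCC(=O)[C@H]23)cc1
F10 | step 11 | 4β-hydroxy-6β-(4-methoxybenzyloxy)-5αH-dauc-8-en-10-one | COc1ccc(CO[C@@H]2CC(C)=CC(=O)[C@@]3(C)CC[C@@](O)(C(C)C)[C@H]23)cc1
F11 | step 11 | 4β,6β-dihydroxy-5αH-dauc-8-en-10-one | O[C@@H]1CC(C)=CC(=O)[C@@]2(C)CC[C@@](O)(C(C)C)[C@H]12
F12 | step 7 | 1β,8-dimethyl-4β,10α-bis(tert-butyldimethylsilyloxy)-5αH-bicyclo[5.3.0]dec-8-en-6α-ol | O[C@H]1CC(C)=C[C@@H](O[Si](C)(C)C(C)(C)C)[C@@]2(C)CC[C@H](O[Si](C)(C)C(C)(C)C)[C@H]12
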